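**Analysis of the target**

The target 22 consists of two bicyclic units joined by one sp2–sp2 bond. One is a 5-hydroxy-7-methyl-1,4-naphthoquinone (the 7-methyljuglone ring system) attached through C2. The other is a 7-methyl-4-oxo-4H-chromene-5-carboxylic acid attached through C8. There is no stereocentre; the aryl–quinone axis is flanked by three ortho substituents (chromone C8a–O1, the C7 methyl, the quinone C1 carbonyl) but is not specified and is not controlled here. The sensitive groups are the peri-hydroxyquinone (bases, nucleophiles, reductants), the γ-pyranone (opened by hydroxide at C2) and a carboxylic acid peri to the pyranone carbonyl, which would be hard to free from an ester at a late stage. The difficulty lies in the chromone benzene ring: it is pentasubstituted (O1, the quinonyl group, CH3, CO2H and the C4 carbonyl), and the inter-unit bond sits between the ring oxygen and the methyl group. The strategy rests on an atom map of the chromone onto a second 7-methyljuglone: O1–C8a is O5–C5, C4a/C4/C3/C2 keep their places, C5–CO2H is C8a–C1, and C7–CH3 and C8 are C7 and C6. The chromone acid is therefore a 7-methyljuglone whose C1–C2 bond is cut, with C1 as the carboxyl group and the peri oxygen bonded to C2. Compound 22 is thus a 1,2-seco derivative of the 2,6'-linked dimer of 7-methyljuglone, and both halves can come from the same Diels–Alder chemistry.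

**Retrosynthetic reasoning**

22 ⇒ 21 ⇒ 20. The peri O–H of 22 is traced back to the O–CH3 of 21, and the quinone of 21 to the para-dimethoxy ring of 20. The unit that must remain a naphthoquinone is kept as its trimethyl ether so that it is not a quinone when the other unit is cleaved, and so that it survives strong base and palladium chemistry. In the forward direction a one-electron oxidant must attack only the electron-rich ring of 20, and a boron Lewis acid only the chelated peri ether of 21.

20 ⇒ 17 (key disconnection). The pyranone O1–C2 bond is cut and the carboxyl carbon is reconnected to C2 with removal of one oxygen, which turns the chromone acid into the hydroxyquinone ring of 17. This is the only disconnection that replaces the crowded pentasubstituted benzene by a ring available from a cycloaddition, with the carboxyl carbon, the ring oxygen, the methyl group and the biaryl position already in place. The forward reaction must insert oxygen between C1 and C2 of the single quinone ring, open the resulting lactone 18 to the keto aldehyde 19, and close the pyranone from the peri phenol. The opening is unavoidable: in 18 the enol carbon C2 is held on the C8a side of the C4–C4a bond, and it can reach the C5 oxygen only after the ring is cut and the side chain has rotated.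

17 ⇒ 13 + 14. The bonds C4a–C5 and C8–C8a of the hydroxyquinone unit are cut. C6 of that unit lies between the hydroxyl and the methyl group and cannot be addressed selectively by substitution on a preformed naphthalene. Placing the aryl group on C2 of diene 13 fixes its position by construction, and the symmetric dienophile 14 removes any regiochemical question. The forward reaction is a cycloaddition, aromatisation through 15 and 16, and oxidation by a second equivalent of 14.

13 ⇒ 12 ⇒ 9 + 11. The silyl dienol ether 13 is the γ-deprotonation product of enoate 12. The aryl–alkenyl bond of 12 is cut to boronate 9 and bromo enoate 11, because a cross-coupling tolerates the tetrasubstituted alkene and the ortho-methoxy group. Compound 11 is one step from 1.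

9 ⇒ 7 ⇒ 5 ⇒ 2 + 3, and 2 ⇒ 1. The boronate comes from bromide 7, and 7 from the bromohydroxyquinone 5 by reductive methylation. Compound 5 is the cycloadduct of diene 2 with the dibromoquinone 3. The bromine of 3 that is consumed directs the regiochemistry; the one that survives marks C2, the carbon that carries the other unit in 22. Everything is drawn from 1, 3, 8 and 14.

**Alternatives that were turned down**

Alternative 1: The benzenoid ring of the hydroxyquinone unit is disconnected last (C4a–C5 and C8–C8a), giving diene 2 and the chromonyl bromoquinone A2. In the forward direction 2 adds across the brominated double bond of A2, and loss of HBr and methanol gives A1, the methyl ester of 22. For it: the halogen directs the regiochemistry, the reaction type is well established, and A1 is one hydrolysis away from 22. Against it: A2 already contains the pentasubstituted chromone, so the hard ring needs its own multistep synthesis, followed by attachment of a quinone precursor, oxidation and a bromination that must place bromine para to the aryl group (the other isomer leads to the 3-aryl quinone). The final step is also saponification of a peri-hindered ester in the presence of a base-labile hydroxyquinone and pyranone. On the reliability of the key step this alternative is stronger. The chosen strategy offers instead a chromone ring obtained from a second copy of the same quinone template with no separate arene synthesis, and a free acid from the start.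

Alternative 2: The carbocycle of the quinone unit is disconnected to an aryne and a furan (C4–C4a and C1–C8a). Fluoride releases the aryne from the silyl triflate A5, and it adds across C2 and C5 of the furyl chromone A4 to give the oxabicycle A3. For it: mild conditions, two C–C bonds in one step, no oxidant near electron-rich rings. Against it: the aryne carries its methoxy group far from the furan substituent, so little orients the addition and the regioisomer with the aryl group on the other alkene carbon should form alongside A3. A3 is also three redox and deprotection operations away from a hydroxyquinone (ring opening to a naphthol, oxidation to the para-quinone, ether cleavage), and A4 and A5 are each multistep targets. It is as convergent as the chosen strategy but leaves both the chromone ring and the regiochemistry unsolved; the chosen route settles both by construction.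

Alternative 3: The chromone benzene ring is disconnected at C5'–C6' and C4a'–C8a'. Diene 13 adds to the acetylenic keto ester A7, and loss of methanol gives the 2-acetylphenol A6, which would be turned into the pyranone by a one-carbon condensation. For it: every step has precedent, and it shares 13 with the chosen route. Against it: the alkyne has an acceptor at each end, so the orientation rests on the difference between a ketone and an ester; the cycloaddition of a hindered silyl diene to an alkyne needs heat; and after A6 there remain the enaminone, the ring closure, cleavage of a peri-hindered ester, the oxidation and the demethylation. That is about six steps from 13 to 22 against four in the chosen route. On precedent it is stronger. The chosen strategy offers the shorter endgame and the free acid directly, and alternative 3 is kept as the fallback for the key step.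

Key step: step 9

Remark: dienes 2 and 13 are taken as mixtures of geometric isomers about the ketene-acetal double bond, and the aryl–quinone axis of the target, which is not specified, is left uncontrolled.

**Route**

Step 1
Reactants: 1 methyl 3-methylbut-2-enoate
Product: 2 [(1-methoxy-3-methylbuta-1,3-dien-1-yl)oxy]trimethylsilane (mixture of geometric isomers)
Conditions: LiN(iPr)2, THF, −78 °C; Me3SiCl, −78 °C to rt
Reagents that add atoms: chlorotrimethylsilane, C[Si](C)(C)Cl
Why: γ-Deprotonation of the enoate by the lithium amide gives the extended dienolate, which the chlorosilane traps on oxygen (silyl dienol ether formation of a vinylketene acetal).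

Step 2
Reactants: 2 [(1-methoxy-3-methylbuta-1,3-dien-1-yl)oxy]trimethylsilane; 3 2,5-dibromo-1,4-benzoquinone
Product: 5 2-bromo-5-hydroxy-7-methylnaphthalene-1,4-dione, via cis-fused cycloadduct 4 (not isolated)
Conditions: THF, −30 °C to rt; SiO2 or 1 M HCl on work-up
Reagents that add atoms: none
Why: Halogen-directed Diels–Alder reaction of a vinylketene acetal with a bromoquinone: the CH2 terminus of the diene bonds to the unsubstituted carbon of a brominated double bond and the acetal carbon to the C–Br carbon. Loss of HBr, methanol and the silyl group aromatises the ring, placing the hydroxyl peri to the carbonyl remote from the surviving bromine.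

Step 3
Reactants: 5 2-bromo-5-hydroxy-7-methylnaphthalene-1,4-dione
Product: 7 2-bromo-1,4,5-trimethoxy-7-methylnaphthalene, via bromonaphthalenetriol 6 (not isolated)
Conditions: Na2S2O4, Bu4NBr, THF/H2O, rt, N2; then aq. KOH, Me2SO4, 0 °C to rt
Reagents that add atoms: dimethyl sulfate, COS(=O)(=O)OC
Why: Reductive methylation: dithionite reduces the quinone to the hydroquinone, and the three phenoxides are O-methylated under phase transfer (Williamson ether synthesis) before air can reoxidise them.

Step 4
Reactants: 7 2-bromo-1,4,5-trimethoxy-7-methylnaphthalene; 8 bis(pinacolato)diboron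
Product: 9 4,4,5,5-tetramethyl-2-(1,4,5-trimethoxy-7-methylnaphthalen-2-yl)-1,3,2-dioxaborolane
Conditions: Pd(dppf)Cl2 (5 mol %), KOAc, 1,4-dioxane, 90 °C
Reagents that add atoms: none
Why: Miyaura borylation: zerovalent palladium inserts into the aryl C–Br bond, and the acetate-activated diboron transfers a boryl group; the mild base avoids biaryl homocoupling.

Step 5
Reactants: 1 methyl 3-methylbut-2-enoate
Product: 11 methyl 2-bromo-3-methylbut-2-enoate, via dibromo ester 10 (not isolated)
Conditions: Br2, CH2Cl2, 0 °C; then Et3N, rt
Reagents that add atoms: bromine, BrBr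
Why: Bromine adds across the enoate, and E2 dehydrobromination removes the acidic α-hydrogen together with the tertiary β-bromide, giving only the conjugated α-bromo enoate.

Step 6
Reactants: 9 4,4,5,5-tetramethyl-2-(1,4,5-trimethoxy-7-methylnaphthalen-2-yl)-1,3,2-dioxaborolane; 11 methyl 2-bromo-3-methylbut-2-enoate
Product: 12 methyl 3-methyl-2-(1,4,5-trimethoxy-7-methylnaphthalen-2-yl)but-2-enoate
Conditions: Pd(OAc)2 (5 mol %), SPhos (2-dicyclohexylphosphino-2',6'-dimethoxybiphenyl, 10 mol %), K3PO4, toluene/H2O, 90 °C
Reagents that add atoms: none
Why: Suzuki–Miyaura coupling: zerovalent palladium with the bulky dialkylbiaryl phosphine inserts into the alkenyl C–Br bond and the phosphate-activated boronate transmetalates. The alkene carries two identical methyl groups, so no geometric isomers can arise.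

Step 7
Reactants: 12 methyl 3-methyl-2-(1,4,5-trimethoxy-7-methylnaphthalen-2-yl)but-2-enoate
Product: 13 {[1-methoxy-3-methyl-2-(1,4,5-trimethoxy-7-methylnaphthalen-2-yl)buta-1,3-dien-1-yl]oxy}trimethylsilane (mixture of geometric isomers)
Conditions: LiN(iPr)2, THF, −78 °C; Me3SiCl, −78 °C to rt
Reagents that add atoms: chlorotrimethylsilane, C[Si](C)(C)Cl
Why: Same silyl dienol ether formation as in step 1; either γ-methyl group gives the same dienolate, and the aryl ethers and the aryl methyl group are not acidic enough to interfere.

Step 8
Reactants: 13 {[1-methoxy-3-methyl-2-(1,4,5-trimethoxy-7-methylnaphthalen-2-yl)buta-1,3-dien-1-yl]oxy}trimethylsilane; 14 1,4-benzoquinone (3 equiv)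
Product: 17 5-hydroxy-7-methyl-6-(1,4,5-trimethoxy-7-methylnaphthalen-2-yl)naphthalene-1,4-dione, via cis-fused cycloadduct 15 (not isolated), via naphthalenetriol 16 (not isolated)
Conditions: CH2Cl2, −30 °C to rt; 1 M HCl/THF on work-up
Reagents that add atoms: none
Why: Diels–Alder reaction of the electron-rich vinylketene acetal with a symmetric quinone, so the aryl group on diene C2 can only end at C6 next to the new hydroxyl. Enolisation and loss of methanol and the silyl group aromatise the adduct, and a second equivalent of benzoquinone oxidises the naphthalenetriol to the hydroxyquinone.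

Step 9
Reactants: 17 5-hydroxy-7-methyl-6-(1,4,5-trimethoxy-7-methylnaphthalen-2-yl)naphthalene-1,4-dione
Product: 20 7-methyl-4-oxo-8-(1,4,5-trimethoxy-7-methylnaphthalen-2-yl)-4H-chromene-5-carboxylic acid, via enol-ester lactone 18 (not isolated), via keto aldehyde 19 (not isolated)
Conditions: CF3CO3H [made in the flask from (CF3CO)2O and urea·H2O2; 1.5 equiv], Na2HPO4, CH2Cl2, 0 °C to rt; aq. Na2S2O3; then 1 M HCl, THF, rt
Reagents that add atoms: trifluoroperacetic acid, OOC(=O)C(F)(F)F; water, O (depending on where water attacks 18, the oxygen of one of the two ends in the carboxyl group and the other is lost on dehydration)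
Why: Proposed new method: the peracid adds to C1, the carbonyl that is not deactivated as a vinylogous acid by the chelated C5 hydroxyl, and the tetrahedral peroxy adduct rearranges with migration of the vinylic C2 to give the seven-membered enol-ester lactone 18 by ring expansion; the closest known reaction types are the Baeyer–Villiger oxidation of conjugated enones to enol esters and the acid-catalysed cyclodehydration of 2-hydroxyaryl 3-oxopropanals to chromones. In 18 the enol carbon C2 is tied to the C8a flank, on the far side of the C4–C4a bond from the C5 oxygen, so the phenol cannot displace the acyloxy group while the lactone is intact. The lactone is a vinylogous mixed anhydride and is therefore opened by water in the acidic second stage, which frees the C1 carboxylic acid and the keto aldehyde 19. Rotation about C4–C4a then brings the aldehyde carbon next to the phenol, which closes the pyranone by 6-exo-trig hemiacetal formation followed by dehydration; this forms the O–C2 bond and leaves the C4 carbonyl peri to the new carboxyl group. No stereocentre is formed. The step needs selectivity between the two carbonyls, between the two possible migrating carbons, and against oxidation of the electron-rich trimethoxynaphthalene. The first rests on the chelation of C4, the second on C8a being an aryl carbon ortho to an acyl group and not activated by the meta hydroxyl, and the third on the phosphate buffer, the small excess of peracid, the low temperature and destruction of the peracid before the aldehyde is released.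

Step 10
Reactants: 20 7-methyl-4-oxo-8-(1,4,5-trimethoxy-7-methylnaphthalen-2-yl)-4H-chromene-5-carboxylic acid
Product: 21 8-(5-methoxy-7-methyl-1,4-dioxo-1,4-dihydronaphthalen-2-yl)-7-methyl-4-oxo-4H-chromene-5-carboxylic acid
Conditions: (NH4)2Ce(NO3)6 (2.5 equiv), MeCN/H2O, 0 °C
Reagents that add atoms: water, O
Why: Oxidative demethylation by tetravalent cerium: the para-dimethoxy ring is oxidised through its radical cation, water adds at C1 and C4, and two molecules of methanol leave. The C5 ether is not para to another oxygen and stays, and the pyranone, the acid and the chromone ring are too electron-poor to react.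

Step 11
Reactants: 21 8-(5-methoxy-7-methyl-1,4-dioxo-1,4-dihydronaphthalen-2-yl)-7-methyl-4-oxo-4H-chromene-5-carboxylic acid
Product: 22 8-(5-hydroxy-7-methyl-1,4-dioxo-1,4-dihydronaphthalen-2-yl)-7-methyl-4-oxo-4H-chromene-5-carboxylic acid (target)
Conditions: BCl3 (4 equiv), CH2Cl2, −78 to 0 °C; H2O
Reagents that add atoms: none
Why: Chelation-assisted ether cleavage: BCl3 bridges the C4 carbonyl and the peri methoxy oxygen and chloride removes the methyl group. It is the only ether left, and the acyloxyborane formed at the acid is hydrolysed on work-up.

**Compound list**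

1 | methyl 3-methylbut-2-enoate | COC(=O)C=C(C)C | starting material
2 | [(1-methoxy-3-methylbuta-1,3-dien-1-yl)oxy]trimethylsilane (mixture of geometric isomers) | COC(O[Si](C)(C)C)=CC(C)=C | intermediate
3 | 2,5-dibromo-1,4-benzoquinone | O=C1C=C(Br)C(=O)C=C1Br | starting material
4 | 2,4a-dibromo-5-methoxy-7-methyl-5-(trimethylsilyloxy)-4a,5,8,8a-tetrahydronaphthalene-1,4-dione (racemic, cis-fused, one enantiomer drawn, both C5 epimers; not isolated) | O=C1C(Br)=CC(=O)[C@]2(Br)[C@H]1CC(C)=CC2(OC)O[Si](C)(C)C | intermediate
5 | 2-bromo-5-hydroxy-7-methylnaphthalene-1,4-dione | O=C1C(Br)=CC(=O)c2c(O)cc(C)cc12 | intermediate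
6 | 2-bromo-7-methylnaphthalene-1,4,5-triol (not isolated) | Oc1c(Br)cc(O)c2c(O)cc(C)cc12 | intermediate
7 | 2-bromo-1,4,5-trimethoxy-7-methylnaphthalene | COc1c(Br)cc(OC)c2c(OC)cc(C)cc12 | intermediate
8 | bis(pinacolato)diboron, 4,4,4',4',5,5,5',5'-octamethyl-2,2'-bi(1,3,2-dioxaborolane) | CC1(C)OB(OC1(C)C)B1OC(C)(C)C(C)(C)O1 | starting material
9 | 4,4,5,5-tetramethyl-2-(1,4,5-trimethoxy-7-methylnaphthalen-2-yl)-1,3,2-dioxaborolane | COc1c(B2OC(C)(C)C(C)(C)O2)cc(OC)c2c(OC)cc(C)cc12 | intermediate
10 | methyl 2,3-dibromo-3-methylbutanoate (racemic; not isolated) | COC(=O)C(Br)C(C)(C)Br | intermediate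
11 | methyl 2-bromo-3-methylbut-2-enoate | COC(=O)C(Br)=C(C)C | intermediate
12 | methyl 3-methyl-2-(1,4,5-trimethoxy-7-methylnaphthalen-2-yl)but-2-enoate | COC(=O)C(=C(C)C)c1cc(OC)c2c(OC)cc(C)cc2c1OC | intermediate
13 | {[1-methoxy-3-methyl-2-(1,4,5-trimethoxy-7-methylnaphthalen-2-yl)buta-1,3-dien-1-yl]oxy}trimethylsilane (mixture of geometric isomers) | COC(O[Si](C)(C)C)=C(C(C)=C)c1cc(OC)c2c(OC)cc(C)cc2c1OC | intermediate
14 | 1,4-benzoquinone | O=C1C=CC(=O)C=C1 | starting material
15 | 5-methoxy-7-methyl-6-(1,4,5-trimethoxy-7-methylnaphthalen-2-yl)-5-(trimethylsilyloxy)-4a,5,8,8a-tetrahydronaphthalene-1,4-dione (racemic, cis-fused, one enantiomer drawn, both C5 epimers; not isolated) | O=C1C=CC(=O)[C@@H]2[C@H]1CC(C)=C(c1cc(OC)c3c(OC)cc(C)cc3c1OC)C2(OC)O[Si](C)(C)C | intermediate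
16 | 7-methyl-6-(1,4,5-trimethoxy-7-methylnaphthalen-2-yl)naphthalene-1,4,5-triol (not isolated) | Oc1ccc(O)c2c(O)c(-c3cc(OC)c4c(OC)cc(C)cc4c3OC)c(C)cc12 | intermediate
17 | 5-hydroxy-7-methyl-6-(1,4,5-trimethoxy-7-methylnaphthalen-2-yl)naphthalene-1,4-dione | COc1c(-c2c(C)cc3C(=O)C=CC(=O)c3c2O)cc(OC)c2c(OC)cc(C)cc12 | intermediate
18 | 6-hydroxy-8-methyl-7-(1,4,5-trimethoxy-7-methylnaphthalen-2-yl)-2-benzoxepine-1,5-dione (not isolated) | O=C1OC=CC(=O)c2c(O)c(-c3cc(OC)c4c(OC)cc(C)cc4c3OC)c(C)cc12 | intermediate
19 | 3-hydroxy-5-methyl-2-(3-oxopropanoyl)-4-(1,4,5-trimethoxy-7-methylnaphthalen-2-yl)benzoic acid (not isolated) | O=CCC(=O)c1c(O)c(-c2cc(OC)c3c(OC)cc(C)cc3c2OC)c(C)cc1C(=O)O | intermediate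
20 | 7-methyl-4-oxo-8-(1,4,5-trimethoxy-7-methylnaphthalen-2-yl)-4H-chromene-5-carboxylic acid | COc1c(-c2c(C)cc(C(=O)O)c3c(=O)ccoc23)cc(OC)c2c(OC)cc(C)cc12 | intermediate
21 | 8-(5-methoxy-7-methyl-1,4-dioxo-1,4-dihydronaphthalen-2-yl)-7-methyl-4-oxo-4H-chromene-5-carboxylic acid | COc1cc(C)cc2c1C(=O)C=C(c1c(C)cc(C(=O)O)c3c(=O)ccoc13)C2=O | intermediate
22 | 8-(5-hydroxy-7-methyl-1,4-dioxo-1,4-dihydronaphthalen-2-yl)-7-methyl-4-oxo-4H-chromene-5-carboxylic acid | Cc1cc(O)c2c(c1)C(=O)C(c1c(C)cc(C(=O)O)c3c(=O)ccoc13)=CC2=O | target

**Step count and weak points**

Total: 11 steps. Longest linear sequence: 10 steps (steps 1–4 and 6–11, from 1 to 22); step 5 is a one-step side branch.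

Step 9 (key step, proposed new method). Three processes can defeat it.
- Peracid addition to the doubly conjugated C1 carbonyl may be slow, or the aryl carbon C8a may migrate in place of the vinylic C2, which gives an aryl ester that cannot become the chromone.
- The electrophilic peracid may hydroxylate the trimethoxynaphthalene ring.
- The aldehyde may be over-oxidised if peracid is still present when the lactone is opened.

Fallback, by known chemistry, from 13 back to 20. Thermal Diels–Alder addition of 13 to the acetylenic keto ester A7, with loss of methanol and the silyl group, would give methyl 2-acetyl-3-hydroxy-5-methyl-4-(1,4,5-trimethoxy-7-methylnaphthalen-2-yl)benzoate F1 (the same compound as A6). Condensation with N,N-dimethylformamide dimethyl acetal would give the enaminone methyl 2-[(2E)-3-(dimethylamino)prop-2-enoyl]-3-hydroxy-5-methyl-4-(1,4,5-trimethoxy-7-methylnaphthalen-2-yl)benzoate F2. HCl would close it, with loss of dimethylamine, to methyl 7-methyl-4-oxo-8-(1,4,5-trimethoxy-7-methylnaphthalen-2-yl)-4H-chromene-5-carboxylate F3. Neutral ester cleavage with Me3SnOH in 1,2-dichloroethane would then give 20, and steps 10 and 11 follow unchanged.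

Step 8 (and the diene formation of step 7). The aryl group on diene C2 is twisted and bulky. Bonding may stop after the first C–C bond (a vinylogous Mukaiyama–Michael product that rearomatises without ring closure), or the silyl ketene acetal may be protonated before it reacts.

Fallback, from 11 (using boronate 9) back to 17, with the biaryl bond made by cross-coupling. Treatment of 11 with LiN(iPr)2 and Me3SiCl would give [(2-bromo-1-methoxy-3-methylbuta-1,3-dien-1-yl)oxy]trimethylsilane F4. Its Diels–Alder reaction with excess 14 would give 6-bromo-5-hydroxy-7-methylnaphthalene-1,4-dione F5, with the bromine fixed at C6 by construction. Reduction with Na2S2O4 and benzylation (BnBr, K2CO3, DMF) would give 1,4,5-tris(benzyloxy)-6-bromo-7-methylnaphthalene F6. Suzuki–Miyaura coupling with 9 (Pd(OAc)2, SPhos, K3PO4) would give 1,4,5-tris(benzyloxy)-7-methyl-6-(1,4,5-trimethoxy-7-methylnaphthalen-2-yl)naphthalene F7. Hydrogenolysis (H2, palladium on carbon) and exposure to air would return 17.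

Step 6. Protodeboronation of the electron-rich, ortho-methoxy boronate may outrun transmetalation to the hindered tetrasubstituted alkenylpalladium species.

Fallback, from 7 back to 12, without a cross-coupling. Bromine–lithium exchange on 7 (n-BuLi, THF, −78 °C) and addition to excess dimethyl oxalate would give methyl 2-oxo-2-(1,4,5-trimethoxy-7-methylnaphthalen-2-yl)acetate F8. Addition of iPrMgCl at −78 °C to the ketone would give racemic methyl 2-hydroxy-3-methyl-2-(1,4,5-trimethoxy-7-methylnaphthalen-2-yl)butanoate F9. Dehydration (SOCl2, pyridine), which can only take the isopropyl hydrogen, would give 12.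

Step 10. Oxidation may be incomplete or run on to degradation, because the ring carries a bulky electron-poor aryl group and the acid and pyranone can bind cerium.

Fallback, from 20 directly to 22, bypassing 21. BBr3 in CH2Cl2 would cleave all three ethers to 8-(1,4,5-trihydroxy-7-methylnaphthalen-2-yl)-7-methyl-4-oxo-4H-chromene-5-carboxylic acid F10. Air or Ag2O would oxidise its para-hydroquinone ring to the hydroxyquinone 22.

**Further compounds**

F1 | step 9 | methyl 2-acetyl-3-hydroxy-5-methyl-4-(1,4,5-trimethoxy-7-methylnaphthalen-2-yl)benzoate | COC(=O)c1cc(C)c(-c2cc(OC)c3c(OC)cc(C)cc3c2OC)c(O)c1C(C)=O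
F2 | step 9 | methyl 2-[(2E)-3-(dimethylamino)prop-2-enoyl]-3-hydroxy-5-methyl-4-(1,4,5-trimethoxy-7-methylnaphthalen-2-yl)benzoate | COC(=O)c1cc(C)c(-c2cc(OC)c3c(OC)cc(C)cc3c2OC)c(O)c1C(=O)/C=C/N(C)C
F3 | step 9 | methyl 7-methyl-4-oxo-8-(1,4,5-trimethoxy-7-methylnaphthalen-2-yl)-4H-chromene-5-carboxylate | COC(=O)c1cc(C)c(-c2cc(OC)c3c(OC)cc(C)cc3c2OC)c2occc(=O)c12
F4 | step 8 | [(2-bromo-1-methoxy-3-methylbuta-1,3-dien-1-yl)oxy]trimethylsilane (mixture of geometric isomers) | COC(O[Si](C)(C)C)=C(Br)C(C)=C
F5 | step 8 | 6-bromo-5-hydroxy-7-methylnaphthalene-1,4-dione | O=C1C=CC(=O)c2c(O)c(Br)c(C)cc12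
F6 | step 8 | 1,4,5-tris(benzyloxy)-6-bromo-7-methylnaphthalene | Brc1c(C)cc2c(OCc3ccccc3)ccc(OCc3ccccc3)c2c1OCc1ccccc1
F7 | step 8 | 1,4,5-tris(benzyloxy)-7-methyl-6-(1,4,5-trimethoxy-7-methylnaphthalen-2-yl)naphthalene | COc1c(-c2c(C)cc3c(OCc4ccccc4)ccc(OCc4ccccc4)c3c2OCc2ccccc2)cc(OC)c2c(OC)cc(C)cc12
F8 | step 6 | methyl 2-oxo-2-(1,4,5-trimethoxy-7-methylnaphthalen-2-yl)acetate | COC(=O)C(=O)c1cc(OC)c2c(OC)cc(C)cc2c1OC
F9 | step 6 | methyl 2-hydroxy-3-methyl-2-(1,4,5-trimethoxy-7-methylnaphthalen-2-yl)butanoate (racemic) | COC(=O)C(O)(C(C)C)c1cc(OC)c2c(OC)cc(C)cc2c1OC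
F10 | step 10 | 8-(1,4,5-trihydroxy-7-methylnaphthalen-2-yl)-7-methyl-4-oxo-4H-chromene-5-carboxylic acid | Oc1c(-c2c(C)cc(C(=O)O)c3c(=O)ccoc23)cc(O)c2c(O)cc(C)cc12
A1 | alternative 1 | methyl 8-(5-hydroxy-7-methyl-1,4-dioxo-1,4-dihydronaphthalen-2-yl)-7-methyl-4-oxo-4H-chromene-5-carboxylate | COC(=O)c1cc(C)c(C2=CC(=O)c3c(O)cc(C)cc3C2=O)c2occc(=O)c12
A2 | alternative 1 | methyl 8-(4-bromo-3,6-dioxocyclohexa-1,4-dien-1-yl)-7-methyl-4-oxo-4H-chromene-5-carboxylate | COC(=O)c1cc(C)c(C2=CC(=O)C(Br)=CC2=O)c2occc(=O)c12
A3 | alternative 2 | methyl 8-(5-methoxy-7-methyl-1,4-dihydro-1,4-epoxynaphthalen-2-yl)-7-methyl-4-oxo-4H-chromene-5-carboxylate (racemic, one enantiomer drawn) | COc1cc(C)cc2c1[C@@H]1O[C@H]2C(c2c(C)cc(C(=O)OC)c3c(=O)ccoc23)=C1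
A4 | alternative 2 | methyl 8-(furan-3-yl)-7-methyl-4-oxo-4H-chromene-5-carboxylate | COC(=O)c1cc(C)c(-c2ccoc2)c2occc(=O)c12
A5 | alternative 2 | 3-methoxy-5-methyl-2-(trimethylsilyl)phenyl trifluoromethanesulfonate | COc1cc(C)cc(OS(=O)(=O)C(F)(F)F)c1[Si](C)(C)C
A6 | alternative 3 | methyl 2-acetyl-3-hydroxy-5-methyl-4-(1,4,5-trimethoxy-7-methylnaphthalen-2-yl)benzoate | COC(=O)c1cc(C)c(-c2cc(OC)c3c(OC)cc(C)cc3c2OC)c(O)c1C(C)=O
A7 | alternative 3 | methyl 4-oxopent-2-ynoate | CC(=O)C#CC(=O)OC
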